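**Retrosynthetic overview**
- Feature: the prenyl carbon C6 lies between O5 and O7 and is the only unsubstituted ortho carbon of O5 (the other, C4a, is the chroman ring fusion). The dimethylpyran is fused across C2'–C3' with its oxygen on C2', whose other ortho carbon C1' carries C3.
- C6–prenyl, C3'–C4'' and O2'–C2'' are therefore all made in one thermal operation from diether 24 (aromatic Claisen, then propargyl Claisen/1,5-H shift/oxa-6π). O-Methylation and desilylation follow.
- 24 comes from phenol 20 by Pd-catalysed O-tert-allylation. The propargyl ether is carried from the B-ring acid, whose O2' and O4' are told apart through the lactone of 2,4-dihydroxyphenylacetic acid.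
- 20 comes from Mitsunobu closure (O1–C2) onto a 2,6-dihydroxy-4-methoxybenzyl unit, where either hydroxyl gives the same chroman. The C3 stereocentre and the C3–C4 bond come from an Evans alkylation with a benzyl bromide made from 5-methoxyresorcinol.
- Ring order: both arenes are bought; the chroman ring closes in step 12 and the dimethylpyran ring in step 15.

Key step: step 15

Remark: isoflavan numbering is used (O1, C2, C3, C4, C4a, C5–C8, C8a; B ring C1'–C6'; pyran carbons C2''–C4''). O4' is carried as a TIPS ether, since an aryl TBS ether would be at risk in the hydroxide and carbonate steps (4 and 16).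

**Route**

Step 1
Reactants: 1 2,4-dihydroxyphenylacetic acid
Product: 2 6-hydroxybenzofuran-2(3H)-one
Conditions: p-TsOH·H2O (5 mol%), toluene, reflux, Dean–Stark
Reagents that add atoms: none
Why: Acid-catalysed lactonisation (intramolecular Fischer esterification) can only engage the ortho hydroxyl, so the five-membered lactone masks the future O2' and leaves the future O4' as the single free phenol.

Step 2
Reactants: 2 6-hydroxybenzofuran-2(3H)-one
Product: 3 6-(triisopropylsilyloxy)benzofuran-2(3H)-one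
Conditions: TIPSCl, imidazole, DMF, 0 °C → rt
Reagents that add atoms: chlorotriisopropylsilane, CC(C)[Si](Cl)(C(C)C)C(C)C
Why: Standard imidazole-mediated O-silylation of the only free phenol, which places the robust silyl group on the future O4' without ambiguity.

Step 3
Reactants: 3 6-(triisopropylsilyloxy)benzofuran-2(3H)-one; 4 3-chloro-3-methylbut-1-yne
Product: 6 methyl 2-[2-(2-methylbut-3-yn-2-yloxy)-4-(triisopropylsilyloxy)phenyl]acetate, via ring-opened methyl ester phenol 5 (not isolated)
Conditions: MeOH (5 equiv), DBU (2.2 equiv), MeCN, 0 °C; then CuCl2·2H2O (1 mol%), 4 (1.5 equiv), 0 °C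
Reagents that add atoms: methanol, CO
Why: Base-promoted methanolysis of the aryl lactone frees the O2' phenoxide, which is trapped by copper-catalysed propargylic etherification (copper acetylide/allenylidene pathway, the usual way to aryl 1,1-dimethylpropargyl ethers); any relactonisation releases methanol that reopens the ring, so material should funnel to the ether.

Step 4
Reactants: 6 methyl 2-[2-(2-methylbut-3-yn-2-yloxy)-4-(triisopropylsilyloxy)phenyl]acetate
Product: 7 2-[2-(2-methylbut-3-yn-2-yloxy)-4-(triisopropylsilyloxy)phenyl]acetic acid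
Conditions: LiOH·H2O, THF/H2O, 0 °C → rt; then cold 1 M HCl to pH 3–4
Reagents that add atoms: lithium hydroxide, [Li+].[OH-]
Why: Saponification of an unhindered methyl arylacetate is fast at 0 °C, and the aryl TIPS ether and the tertiary propargyl ether should tolerate brief exposure to hydroxide.

Step 5
Reactants: 7 2-[2-(2-methylbut-3-yn-2-yloxy)-4-(triisopropylsilyloxy)phenyl]acetic acid; 8 (R)-4-benzyloxazolidin-2-one
Product: 10 (R)-4-benzyl-3-{2-[2-(2-methylbut-3-yn-2-yloxy)-4-(triisopropylsilyloxy)phenyl]acetyl}oxazolidin-2-one, via mixed pivalic anhydride 9 (not isolated)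
Conditions: PivCl, Et3N, THF, −20 °C; then 8, LiCl, −20 °C → rt
Reagents that add atoms: none
Why: N-Acylation of the oxazolidinone through the mixed pivalic anhydride under LiCl/Et3N activation avoids any strong base, so the terminal alkyne is not touched.

Step 6
Reactants: 11 5-methoxyresorcinol
Product: 12 1-methoxy-3,5-bis(methoxymethoxy)benzene
Conditions: MOMCl, i-Pr2NEt, CH2Cl2, 0 °C → rt
Reagents that add atoms: chloromethyl methyl ether, COCCl
Why: Double O-alkylation of a symmetric resorcinol gives two MOM ethers that protect the phenols and serve as directing groups for the next step.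

Step 7
Reactants: 12 1-methoxy-3,5-bis(methoxymethoxy)benzene
Product: 14 [4-methoxy-2,6-bis(methoxymethoxy)phenyl]methanol, via aryllithium 13 (not isolated)
Conditions: n-BuLi, TMEDA, THF, 0 °C; (CH2O)n, 0 °C → rt; H2O
Reagents that add atoms: formaldehyde (as paraformaldehyde), C=O
Why: Directed ortho-metalation should favour the carbon flanked by the two chelating MOM ethers over those flanked by one MOM and the methoxy group, and hydroxymethylation of the aryllithium places the future C4 between the two oxygens, para to the methoxy group.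

Step 8
Reactants: 14 [4-methoxy-2,6-bis(methoxymethoxy)phenyl]methanol
Product: 15 2-(bromomethyl)-5-methoxy-1,3-bis(methoxymethoxy)benzene
Conditions: CBr4, PPh3, CH2Cl2, −20 °C; cold filtration through neutral alumina; used at once as a THF solution
Reagents that add atoms: tetrabromomethane, BrC(Br)(Br)Br
Why: The Appel reaction converts the benzylic alcohol to the bromide without acid, which matters for the MOM groups and for this very electron-rich, ionisation-prone benzylic system.

Step 9
Reactants: 10 (R)-4-benzyl-3-{2-[2-(2-methylbut-3-yn-2-yloxy)-4-(triisopropylsilyloxy)phenyl]acetyl}oxazolidin-2-one; 15 2-(bromomethyl)-5-methoxy-1,3-bis(methoxymethoxy)benzene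
Product: 17 (R)-4-benzyl-3-{(2R)-3-[4-methoxy-2,6-bis(methoxymethoxy)phenyl]-2-[2-(2-methylbut-3-yn-2-yloxy)-4-(triisopropylsilyloxy)phenyl]propanoyl}oxazolidin-2-one, via sodium Z-enolate 16 (not isolated)
Conditions: NaHMDS (1.05 equiv), THF, −78 °C; then 15, −78 → −40 °C
Reagents that add atoms: none
Why: Evans alkylation: the chelated Z-enolate is alkylated on the face opposite the auxiliary benzyl group, which with the (R)-auxiliary and the aryl group as enolate substituent should set the (R) configuration of the future C3; the imide α-proton is far more acidic than the alkyne C–H, so one equivalent of base suffices.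

Step 10
Reactants: 17 (R)-4-benzyl-3-{(2R)-3-[4-methoxy-2,6-bis(methoxymethoxy)phenyl]-2-[2-(2-methylbut-3-yn-2-yloxy)-4-(triisopropylsilyloxy)phenyl]propanoyl}oxazolidin-2-one
Product: 18 (2R)-3-[4-methoxy-2,6-bis(methoxymethoxy)phenyl]-2-[2-(2-methylbut-3-yn-2-yloxy)-4-(triisopropylsilyloxy)phenyl]propan-1-ol
Conditions: LiBH4, H2O (2 equiv), Et2O, 0 °C
Reagents that add atoms: none
Why: Reductive cleavage of the N-acyl oxazolidinone with lithium borohydride gives the primary alcohol under conditions mild enough to leave the α-aryl stereocentre, the silyl ether and the alkyne intact.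

Step 11
Reactants: 18 (2R)-3-[4-methoxy-2,6-bis(methoxymethoxy)phenyl]-2-[2-(2-methylbut-3-yn-2-yloxy)-4-(triisopropylsilyloxy)phenyl]propan-1-ol
Product: 19 2-{(2R)-3-hydroxy-2-[2-(2-methylbut-3-yn-2-yloxy)-4-(triisopropylsilyloxy)phenyl]propyl}-5-methoxybenzene-1,3-diol
Conditions: conc. HCl (cat.), MeOH, 40 °C
Reagents that add atoms: none
Why: Acid-catalysed acetal exchange with methanol removes both MOM groups, while the aryl TIPS ether and the tertiary propargyl ether (which ionises less readily than a tert-butyl ether) should survive dilute methanolic acid.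

Step 12
Reactants: 19 2-{(2R)-3-hydroxy-2-[2-(2-methylbut-3-yn-2-yloxy)-4-(triisopropylsilyloxy)phenyl]propyl}-5-methoxybenzene-1,3-diol
Product: 20 (R)-7-methoxy-3-[2-(2-methylbut-3-yn-2-yloxy)-4-(triisopropylsilyloxy)phenyl]chroman-5-ol
Conditions: PPh3, DIAD, THF (0.02 M), 0 °C → rt
Reagents that add atoms: none
Why: Intramolecular Mitsunobu etherification (6-exo-tet at the primary carbon) closes the chroman; the two phenols are equivalent by rotation about the aryl–CH2 bond, so one product results, the stereocentre is not a reacting centre, and the unused phenol is the 5-OH.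

Step 13
Reactants: 21 2-methylbut-3-en-2-ol
Product: 23 isobutyl 2-methylbut-3-en-2-yl carbonate, via lithium alkoxide 22 (not isolated)
Conditions: n-BuLi, THF, 0 °C; then i-BuOCOCl, 0 °C → rt
Reagents that add atoms: isobutyl chloroformate, CC(C)COC(Cl)=O
Why: Acylation of the tertiary lithium alkoxide with a chloroformate is the standard route to the mixed carbonate used for reverse prenylation.

Step 14
Reactants: 20 (R)-7-methoxy-3-[2-(2-methylbut-3-yn-2-yloxy)-4-(triisopropylsilyloxy)phenyl]chroman-5-ol; 23 isobutyl 2-methylbut-3-en-2-yl carbonate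
Product: 24 (R)-7-methoxy-5-(2-methylbut-3-en-2-yloxy)-3-[2-(2-methylbut-3-yn-2-yloxy)-4-(triisopropylsilyloxy)phenyl]chromane
Conditions: Pd(PPh3)4 (5 mol%), THF, 0 °C
Reagents that add atoms: none
Why: Decarboxylative Tsuji–Trost O-allylation: the phenoxide attacks the more substituted terminus of the 1,1-dimethyl-π-allyl palladium complex under kinetic control to give the tertiary allyl ether, and the aryl propargyl ether is a far poorer partner for Pd(0) than the allylic carbonate.

Step 15
Reactants: 24 (R)-7-methoxy-5-(2-methylbut-3-en-2-yloxy)-3-[2-(2-methylbut-3-yn-2-yloxy)-4-(triisopropylsilyloxy)phenyl]chromane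
Product: 27 (R)-3-[2,2-dimethyl-5-(triisopropylsilyloxy)-2H-chromen-8-yl]-7-methoxy-6-(3-methylbut-2-enyl)chroman-5-ol, via prenylphenol propargyl ether 25 (not isolated), via allenylphenol 26 (not isolated)
Conditions: PhNEt2 (degassed, 0.05 M), Ar, 120 °C then 185 °C
Reagents that add atoms: none
Why: On heating, the O5 1,1-dimethylallyl ether should undergo a chair-like [3,3] shift to C6 and the dienone tautomerises to prenylphenol 25; at the higher temperature the O2' 1,1-dimethylpropargyl ether shifts [3,3] to C3', the allenyl dienone enolises to allenylphenol 26, and a 1,5-hydrogen shift from the new 2'-OH gives an o-quinone methide that closes. The closest known reaction types are the thermal aromatic Claisen rearrangement of aryl 1,1-dimethylallyl ethers to o-prenylphenols and the propargyl Claisen route from aryl 1,1-dimethylpropargyl ethers to 2,2-dimethyl-2H-chromenes, here run consecutively in one flask with the aniline solvent as acid scavenger. The only ring formed, the six-membered dimethylpyran, closes by thermal disrotatory oxa-6π electrocyclisation (O2'–C2'' bond). No stereocentre is created, and C3, a non-acidic methine remote from both reacting sites, should be unaffected under neutral thermal conditions. Only regioselectivity is needed: C6 is the sole unsubstituted ortho carbon of O5 (C4a is the ring fusion) and C3' the sole unsubstituted ortho carbon of O2' (C1' carries C3), while the silyl ether on O4' leaves O2' as the only oxygen that can deliver the hydrogen and close the pyran, so only the angular chromene can form.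

Step 16
Reactants: 27 (R)-3-[2,2-dimethyl-5-(triisopropylsilyloxy)-2H-chromen-8-yl]-7-methoxy-6-(3-methylbut-2-enyl)chroman-5-ol
Product: 28 (R)-3-[2,2-dimethyl-5-(triisopropylsilyloxy)-2H-chromen-8-yl]-5,7-dimethoxy-6-(3-methylbut-2-enyl)chromane
Conditions: MeI, K2CO3, acetone, 50 °C
Reagents that add atoms: iodomethane, CI
Why: Williamson methylation of the only free phenol; anhydrous carbonate in acetone should leave the aryl TIPS ether in place.

Step 17
Reactants: 28 (R)-3-[2,2-dimethyl-5-(triisopropylsilyloxy)-2H-chromen-8-yl]-5,7-dimethoxy-6-(3-methylbut-2-enyl)chromane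
Product: 29 kanzonol I, (R)-8-[5,7-dimethoxy-6-(3-methylbut-2-enyl)chroman-3-yl]-2,2-dimethyl-2H-chromen-5-ol
Conditions: TBAF, AcOH (1:1), THF, 0 °C
Reagents that add atoms: none
Why: Buffered fluoride desilylation of the aryl silyl ether liberates the 4'-OH without affecting the chromene, the prenyl group or the methyl ethers.

**Compound list**
1 | 2,4-dihydroxyphenylacetic acid | OC(=O)Cc1ccc(O)cc1O | starting material
2 | 6-hydroxybenzofuran-2(3H)-one | O=C1Cc2ccc(O)cc2O1 | intermediate
3 | 6-(triisopropylsilyloxy)benzofuran-2(3H)-one | O=C1Cc2ccc(O[Si](C(C)C)(C(C)C)C(C)C)cc2O1 | intermediate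
4 | 3-chloro-3-methylbut-1-yne | CC(C)(Cl)C#C | starting material
5 | methyl 2-[2-hydroxy-4-(triisopropylsilyloxy)phenyl]acetate | COC(=O)Cc1ccc(O[Si](C(C)C)(C(C)C)C(C)C)cc1O | intermediate
6 | methyl 2-[2-(2-methylbut-3-yn-2-yloxy)-4-(triisopropylsilyloxy)phenyl]acetate | COC(=O)Cc1ccc(O[Si](C(C)C)(C(C)C)C(C)C)cc1OC(C)(C)C#C | intermediate
7 | 2-[2-(2-methylbut-3-yn-2-yloxy)-4-(triisopropylsilyloxy)phenyl]acetic acid | OC(=O)Cc1ccc(O[Si](C(C)C)(C(C)C)C(C)C)cc1OC(C)(C)C#C | intermediate
8 | (R)-4-benzyloxazolidin-2-one | O=C1N[C@H](Cc2ccccc2)CO1 | starting material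
9 | mixed pivalic anhydride of acid 7 | CC(C)(C)C(=O)OC(=O)Cc1ccc(O[Si](C(C)C)(C(C)C)C(C)C)cc1OC(C)(C)C#C | intermediate
10 | (R)-4-benzyl-3-{2-[2-(2-methylbut-3-yn-2-yloxy)-4-(triisopropylsilyloxy)phenyl]acetyl}oxazolidin-2-one | O=C(Cc1ccc(O[Si](C(C)C)(C(C)C)C(C)C)cc1OC(C)(C)C#C)N1[C@H](Cc2ccccc2)COC1=O | intermediate
11 | 5-methoxyresorcinol | COc1cc(O)cc(O)c1 | starting material
12 | 1-methoxy-3,5-bis(methoxymethoxy)benzene | COCOc1cc(OC)cc(OCOC)c1 | intermediate
13 | [4-methoxy-2,6-bis(methoxymethoxy)phenyl]lithium | [Li]c1c(OCOC)cc(OC)cc1OCOC | intermediate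
14 | [4-methoxy-2,6-bis(methoxymethoxy)phenyl]methanol | OCc1c(OCOC)cc(OC)cc1OCOC | intermediate
15 | 2-(bromomethyl)-5-methoxy-1,3-bis(methoxymethoxy)benzene | BrCc1c(OCOC)cc(OC)cc1OCOC | intermediate
16 | sodium (Z)-enolate of imide 10 | [Na+].[O-]/C(=C\c1ccc(O[Si](C(C)C)(C(C)C)C(C)C)cc1OC(C)(C)C#C)N1[C@H](Cc2ccccc2)COC1=O | intermediate
17 | (R)-4-benzyl-3-{(2R)-3-[4-methoxy-2,6-bis(methoxymethoxy)phenyl]-2-[2-(2-methylbut-3-yn-2-yloxy)-4-(triisopropylsilyloxy)phenyl]propanoyl}oxazolidin-2-one | O=C([C@H](Cc1c(OCOC)cc(OC)cc1OCOC)c1ccc(O[Si](C(C)C)(C(C)C)C(C)C)cc1OC(C)(C)C#C)N1[C@H](Cc2ccccc2)COC1=O | intermediate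
18 | (2R)-3-[4-methoxy-2,6-bis(methoxymethoxy)phenyl]-2-[2-(2-methylbut-3-yn-2-yloxy)-4-(triisopropylsilyloxy)phenyl]propan-1-ol | OC[C@H](Cc1c(OCOC)cc(OC)cc1OCOC)c1ccc(O[Si](C(C)C)(C(C)C)C(C)C)cc1OC(C)(C)C#C | intermediate
19 | 2-{(2R)-3-hydroxy-2-[2-(2-methylbut-3-yn-2-yloxy)-4-(triisopropylsilyloxy)phenyl]propyl}-5-methoxybenzene-1,3-diol | OC[C@H](Cc1c(O)cc(OC)cc1O)c1ccc(O[Si](C(C)C)(C(C)C)C(C)C)cc1OC(C)(C)C#C | intermediate
20 | (R)-7-methoxy-3-[2-(2-methylbut-3-yn-2-yloxy)-4-(triisopropylsilyloxy)phenyl]chroman-5-ol | COc1cc2c(c(O)c1)C[C@H](c1ccc(O[Si](C(C)C)(C(C)C)C(C)C)cc1OC(C)(C)C#C)CO2 | intermediate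
21 | 2-methylbut-3-en-2-ol | CC(C)(O)C=C | starting material
22 | lithium 2-methylbut-3-en-2-olate | [Li+].[O-]C(C)(C)C=C | intermediate
23 | isobutyl 2-methylbut-3-en-2-yl carbonate | CC(C)COC(=O)OC(C)(C)C=C | intermediate
24 | (R)-7-methoxy-5-(2-methylbut-3-en-2-yloxy)-3-[2-(2-methylbut-3-yn-2-yloxy)-4-(triisopropylsilyloxy)phenyl]chromane | COc1cc2c(c(OC(C)(C)C=C)c1)C[C@H](c1ccc(O[Si](C(C)C)(C(C)C)C(C)C)cc1OC(C)(C)C#C)CO2 | intermediate
25 | (R)-7-methoxy-6-(3-methylbut-2-enyl)-3-[2-(2-methylbut-3-yn-2-yloxy)-4-(triisopropylsilyloxy)phenyl]chroman-5-ol | COc1cc2c(c(O)c1CC=C(C)C)C[C@H](c1ccc(O[Si](C(C)C)(C(C)C)C(C)C)cc1OC(C)(C)C#C)CO2 | intermediate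
26 | (R)-3-[2-hydroxy-3-(3-methylbuta-1,2-dienyl)-4-(triisopropylsilyloxy)phenyl]-7-methoxy-6-(3-methylbut-2-enyl)chroman-5-ol | COc1cc2c(c(O)c1CC=C(C)C)C[C@H](c1ccc(O[Si](C(C)C)(C(C)C)C(C)C)c(C=C=C(C)C)c1O)CO2 | intermediate
27 | (R)-3-[2,2-dimethyl-5-(triisopropylsilyloxy)-2H-chromen-8-yl]-7-methoxy-6-(3-methylbut-2-enyl)chroman-5-ol | COc1cc2c(c(O)c1CC=C(C)C)C[C@H](c1ccc(O[Si](C(C)C)(C(C)C)C(C)C)c3c1OC(C)(C)C=C3)CO2 | intermediate
28 | (R)-3-[2,2-dimethyl-5-(triisopropylsilyloxy)-2H-chromen-8-yl]-5,7-dimethoxy-6-(3-methylbut-2-enyl)chromane | COc1cc2c(c(OC)c1CC=C(C)C)C[C@H](c1ccc(O[Si](C(C)C)(C(C)C)C(C)C)c3c1OC(C)(C)C=C3)CO2 | intermediate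
29 | kanzonol I | COc1cc2c(c(OC)c1CC=C(C)C)C[C@H](c1ccc(O)c3c1OC(C)(C)C=C3)CO2 | target

**Totals**
Total step count: 17.
Longest linear sequence: 13 steps (1–5, 9–12, 14–17, from 2,4-dihydroxyphenylacetic acid).

**Steps most likely to fail**

1. Step 15. The tertiary allyl ether may fragment thermally (loss of isoprene) before it rearranges. The propargyl unit may also migrate to the substituted C1' and the blocked allenyl dienone be consumed by cycloaddition, or the prenylphenol may degrade during the hotter second stage. Fallback, from 24 and back at 28: the two rearrangements are run apart. Diether 24 is heated only to 100 °C in toluene, where the tertiary allyl ether should rearrange and the propargyl ether should not, and 25 is isolated. Its phenol is methylated (MeI, K2CO3, acetone) to give (R)-5,7-dimethoxy-6-(3-methylbut-2-enyl)-3-[2-(2-methylbut-3-yn-2-yloxy)-4-(triisopropylsilyloxy)phenyl]chromane F1. This compound alone is then heated in PhNEt2 at 185 °C, so that the propargyl Claisen/1,5-H shift/oxa-6π sequence delivers 28 directly.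

2. Step 9. Ionisation and self-condensation of the trioxygenated benzylic bromide may outrun C-alkylation of the enolate. Fallback, from 12 and 7 and back at 18: the benzylic carbon is introduced at the aldehyde oxidation level.
   - Aryllithium 13 (from 12) is quenched with DMF to give the stable 4-methoxy-2,6-bis(methoxymethoxy)benzaldehyde F2.
   - Acid 7 is loaded, as in step 5, on (S)-4-benzyloxazolidin-2-one to give the enantiomeric-auxiliary imide F3. The antipode is needed because the boron aldol uses the enolate face opposite to that of the chelated alkylation.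
   - Evans syn-aldol reaction (Bu2BOTf, i-Pr2NEt, CH2Cl2, −78 → 0 °C) of this imide with the aldehyde gives the (2S,3S)-β-hydroxy imide F4.
   - Ionic deoxygenation of its highly stabilised benzylic alcohol (Et3SiH, BF3·OEt2, CH2Cl2, −78 °C) gives the (2R)-propanoyl imide F5.
   - LiBH4 reduction as in step 10 then gives 18.

3. Step 14. The kinetic branched ether may isomerise to the linear prenyl ether through re-ionisation by Pd(0), or the terminal alkyne may interfere with the catalyst. Fallback, from 20 and back at 27: the chromene is made first so that no alkyne remains.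
   - Phenol 20 is heated (PhNEt2, 185 °C) to give (R)-3-[2,2-dimethyl-5-(triisopropylsilyloxy)-2H-chromen-8-yl]-7-methoxychroman-5-ol F6.
   - Its 5-OH is etherified with 4 under the copper conditions of step 3 (CuCl2 cat., DBU, MeCN, 0 °C) to give the 5-O-(1,1-dimethylpropargyl) ether F7.
   - Lindlar semihydrogenation (Pd/CaCO3/Pb, quinoline, H2, EtOAc) gives the 5-O-(1,1-dimethylallyl) ether F8.
   - Heating this ether at 110 °C in toluene effects the aromatic Claisen shift to C6 and gives 27.

**Further compounds**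
F1 | step 15 | (R)-5,7-dimethoxy-6-(3-methylbut-2-enyl)-3-[2-(2-methylbut-3-yn-2-yloxy)-4-(triisopropylsilyloxy)phenyl]chromane | COc1cc2c(c(OC)c1CC=C(C)C)C[C@H](c1ccc(O[Si](C(C)C)(C(C)C)C(C)C)cc1OC(C)(C)C#C)CO2
F2 | step 9 | 4-methoxy-2,6-bis(methoxymethoxy)benzaldehyde | COCOc1cc(OC)cc(OCOC)c1C=O
F3 | step 9 | (S)-4-benzyl-3-{2-[2-(2-methylbut-3-yn-2-yloxy)-4-(triisopropylsilyloxy)phenyl]acetyl}oxazolidin-2-one | O=C(Cc1ccc(O[Si](C(C)C)(C(C)C)C(C)C)cc1OC(C)(C)C#C)N1[C@@H](Cc2ccccc2)COC1=O
F4 | step 9 | (S)-4-benzyl-3-{(2S,3S)-3-hydroxy-3-[4-methoxy-2,6-bis(methoxymethoxy)phenyl]-2-[2-(2-methylbut-3-yn-2-yloxy)-4-(triisopropylsilyloxy)phenyl]propanoyl}oxazolidin-2-one | O=C([C@H]([C@H](O)c1c(OCOC)cc(OC)cc1OCOC)c1ccc(O[Si](C(C)C)(C(C)C)C(C)C)cc1OC(C)(C)C#C)N1[C@@H](Cc2ccccc2)COC1=O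
F5 | step 9 | (S)-4-benzyl-3-{(2R)-3-[4-methoxy-2,6-bis(methoxymethoxy)phenyl]-2-[2-(2-methylbut-3-yn-2-yloxy)-4-(triisopropylsilyloxy)phenyl]propanoyl}oxazolidin-2-one | O=C([C@H](Cc1c(OCOC)cc(OC)cc1OCOC)c1ccc(O[Si](C(C)C)(C(C)C)C(C)C)cc1OC(C)(C)C#C)N1[C@@H](Cc2ccccc2)COC1=O
F6 | step 14 | (R)-3-[2,2-dimethyl-5-(triisopropylsilyloxy)-2H-chromen-8-yl]-7-methoxychroman-5-ol | COc1cc2c(c(O)c1)C[C@H](c1ccc(O[Si](C(C)C)(C(C)C)C(C)C)c3c1OC(C)(C)C=C3)CO2
F7 | step 14 | (R)-3-[2,2-dimethyl-5-(triisopropylsilyloxy)-2H-chromen-8-yl]-7-methoxy-5-(2-methylbut-3-yn-2-yloxy)chromane | COc1cc2c(c(OC(C)(C)C#C)c1)C[C@H](c1ccc(O[Si](C(C)C)(C(C)C)C(C)C)c3c1OC(C)(C)C=C3)CO2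
F8 | step 14 | (R)-3-[2,2-dimethyl-5-(triisopropylsilyloxy)-2H-chromen-8-yl]-7-methoxy-5-(2-methylbut-3-en-2-yloxy)chromane | COc1cc2c(c(OC(C)(C)C=C)c1)C[C@H](c1ccc(O[Si](C(C)C)(C(C)C)C(C)C)c3c1OC(C)(C)C=C3)CO2
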